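**Analysis of the target**

The target (25) is a biflavone in which two flavone units are joined by one carbon–carbon bond, from C3 of unit 1 to C6 of unit 2. Unit 1 is 5-hydroxy-7-methoxy-2-(4-methoxyphenyl)chromen-4-one (benzo ring A, pyranone ring C, anisyl ring B); unit 2 is a 5,7,4′-trihydroxyflavone of the apigenin type (benzo ring D, pyranone ring E, hydroxyphenyl ring F). There is no stereocentre; the C3–C6 bond is an axis with four ortho substituents (the C2 aryl group and the C4 carbonyl on one side, the 5- and 7-hydroxyls on the other), but the structure is drawn without axial configuration, so nothing has to be controlled. The sensitive elements are five phenolic hydroxyls, two of them chelated to a pyranone carbonyl, beside two methyl ethers that must survive, and the 5-hydroxyflavone unit 2, whose 6- and 8-substituted forms can interconvert by ring opening in hot strong acid (Wessely–Moser rearrangement). The synthesis is hard for three reasons: the inter-unit bond joins two fully substituted sp2 carbons, ring D is a phloroglucinol nucleus onto which a pyranone can in principle be fused in two ways (6- or 8-linked), and seven oxygens must be sorted into two that stay methylated and five that end free. The feature on which the plan rests is that in unit 2 the ring oxygen O1 is bound to C8a, which is para to C6 across ring D. A ring-D phenol with its free hydroxyl at the future O1 position, unit 1 on the para carbon and identical ether groups on the two carbons in between is therefore symmetric, and closing ring E at C4–C4a on either of its two equivalent ortho carbons gives the 6-linked isomer only.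

**Retrosynthetic reasoning**

The last disconnection is only a change of protecting groups. Compound 24 carries the five oxygens that are free in 25 as three benzyl ethers (O5, O7 and O4′ of unit 2) and one methyl ether (O5 of unit 1) that lies peri to the unit 1 carbonyl. The two methyl ethers that stay (O7 and O4′ of unit 1) have no carbonyl neighbour. A boron trihalide cleaves benzyl ethers and chelated methyl ethers but not isolated aryl methyl ethers, so one step should sort all the oxygens, without the hot protic acid that could scramble the 6-linkage.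

Ring E is opened at C4–C4a of unit 2, which leads back to the (Z)-β-aryloxycinnamic acid 22. This bond is chosen over O1–C2 or the C3–C6 axis because the carbon to be acylated then lies on the symmetric ring D of 22: O1 is in place, unit 1 is para to it, and the two carbons ortho to it are equivalent. The forward reaction, an intramolecular Friedel–Crafts acylation through acid chloride 23, only has to find one of two identical positions on a ring activated by three oxygens. What is gained is a ring closure that cannot give the 8-linked isomer.

Acid 22 comes from ester 21 by saponification, and 21 is cut at the vinyl ether bond O1–C2 of unit 2 into phenol 17 and ynoate 20. Conjugate addition of a phenoxide to an arylpropiolate brings in C2, C3 and C4 of ring E together with ring F in one step. By anti addition it places the carboxyl group on the side of the aryloxy group, as the ring closure requires. Ynoate 20 is cut at its aryl–alkyne bond into iodide 18 and propiolate 19 (Sonogashira coupling); ring F carries a benzyl ether so that it leaves with the others at the end.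

Phenol 17 is the allyl ether 16 after deallylation. The para oxygen of ring D needs a group of its own, distinct from benzyl and methyl, and allyl comes off under neutral conditions. Ring C of unit 1 in 16 is cut at O1–C2 and C2–C3, giving the 2-hydroxydeoxybenzoin 12 and acid chloride 13 (Baker–Venkataraman sequence through 14 and 15). A cut at the C3–C6 bond itself, meaning a cross-coupling in the forward sense, was not taken: both carbons are flanked by two substituents, and an arylmetal species of ring D with two ortho alkoxy groups would be prone to protodemetalation. In 12 that bond already exists as an ordinary benzylic C–C bond, so the crowded axis is never made by coupling.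

Deoxybenzoin 12 is cut at the ketone–ring A bond (C4–C4a of unit 1). Acylating the symmetric arene 9 with arylacetic acid 8 gives ketone 11 with no positional question. The phenol needed for ring C is then uncovered by cleaving one of the two equivalent ortho methyl ethers with the help of the neighbouring carbonyl. This two-step path is preferred to direct acylation of a phenol under the hot, strongly Lewis-acidic conditions usual for that reaction, which the benzyl ethers and the electron-rich ring D of 8 would not be expected to tolerate.

Acid 8 is traced back through nitrile 6 to aldehyde 4, a one-carbon homologation run under basic conditions so that the very electron-rich benzylic position is never ionised. Aldehyde 4 is the allyl ether of hydroxyaldehyde 3, and 3 comes from the symmetric phenol 1 by formylation para to the hydroxyl. Formylating the free phenol, not an ether of it, is what sets the para oxygen apart from the two flanking ones: in 1 the carbon para to the hydroxyl is unique, whereas in a triether two of the three ring positions would lead to the wrong isomer.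

**Alternatives that were turned down**

Alternative 1: Here the C3(unit 1)–C6(unit 2) bond is traced back to a 1,2-shift of ring D, and O1–C2 of unit 1 to a ketalisation–cyclisation. The precursor is the β,β-diaryl enone A2, and the product is the silyl ether A1.
- Forward step: Tl(NO3)3·3H2O in methanol with trimethyl orthoformate adds across the enone (trivalent thallium at the α-carbon, methanol at the β-carbon). Ring D migrates to the α-carbon as thallium leaves in its monovalent state, and acid in the same pot removes the methoxymethyl group and closes ring C.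
- For it: the crowded bond is made intramolecularly, by migration of the most electron-rich aryl group, which is mechanistically favourable. Ring D needs no one-carbon homologation to an arylacetic acid, and on that point this alternative is stronger than the chosen route.
- Against it: A2 is a triaryl-substituted enone that would have to come from a hindered ketone–ketone condensation, so the steps saved are spent again. The β-carbon that methanol must attack is shielded by two ortho benzyloxy groups. Trivalent thallium is an oxidant and an electrophile toward phloroglucinol-type rings A and D, the nitric acid set free threatens the silyl ether, and the reagent is toxic and stoichiometric.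
- Comparison: A1 is only a silyl-protected form of 17, so ring E would still have to be closed as in the chosen route. The alternative replaces eight predictable steps by one uncertain oxidation of an advanced intermediate. The chosen route instead makes the same bond early, as a plain benzylic bond, with classical reactions.

Alternative 2: Ring C of unit 1 is cut at C3–C4 and O1–C2 into salicylaldehyde A4 and diarylalkyne A5, and the product is the methoxymethyl ether A3.
- Forward step: [Cp*RhCl2]2 with Cu(OAc)2 as oxidant. Phenoxide-directed cleavage of the aldehyde C–H bond gives an acyl rhodium species, the alkyne inserts, and C–O reductive elimination closes the ring. Cu(OAc)2 returns monovalent rhodium to trivalent rhodium.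
- For it: it is the most convergent way to a 3-arylflavone. A4 can be bought, and two bonds and a ring form in one catalytic step. On step count up to the 3-arylflavone it is clearly stronger than the chosen route.
- Against it: the acyl group must bond to the alkyne carbon that bears ring D, the terminus with two ortho benzyloxy groups. Steric control would send it to the anisyl-bearing carbon and give the isomer with ring D at C2, and the electronic difference between two electron-rich aryl groups is small. The aldehyde is flanked by a methoxy group, and decarbonylation competes. A5 itself needs a ring-D halide with the halogen between the two benzyloxy groups, so the ring-D regiochemistry is not avoided.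
- Comparison: the chosen route gives up convergence here and offers fixed connectivity in its place. In 12 ring D is already attached to the carbon that becomes C3 before ring C exists, so no positional isomer can form. A3 would also still need ring E.

Alternative 3: Ring C of unit 1 is cut at C4a–C4, C4–C3 and O1–C2 into aryl iodide A7, carbon monoxide and ketone A8 (the ring-A hydroxyl and the para oxygen of ring D are assumed to travel as methoxymethyl ethers), and the product is the phenol A6.
- Forward step: Pd(dba)2 and Xantphos with a base. Zerovalent palladium inserts into A7, carbon monoxide gives an aroyl palladium species, and this acylates the enolate of A8 at carbon to a 1,3-diketone. HCl in methanol then removes the acetal groups and cyclodehydrates.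
- For it: it is a three-component assembly of a known reaction type. A6 is identical with compound 17 and arrives with the para oxygen already free, so it saves the deallylation and the demethylation of the chosen route. On those points it is stronger.
- Against it: the aroyl palladium intermediate is flanked by two ortho oxygens and must couple with a hindered α-aryl enolate to create a carbon bearing three bulky groups, so reductive elimination is expected to be slow and O-acylation or non-carbonylative arylation can compete. A8 needs the same ring-D arylacetic acid as the chosen route plus a further step to the aryl ketone, so the overall length is no shorter.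
- Comparison: the chosen route reaches the same type of diketone (15) by an intramolecular acyl transfer that does not depend on a congested reductive elimination or on handling carbon monoxide.

Key step: step 12

**Route**

Assumption: 3,5-bis(benzyloxy)phenol (1) is regarded as a purchasable building block, and the hindered C3–C6 axis of 25, which the target structure leaves undefined, is not treated as a stereochemical element.

Step 1
Reactants: 1 3,5-bis(benzyloxy)phenol
Product: 3 2,6-bis(benzyloxy)-4-hydroxybenzaldehyde, via iminium chloride 2 (not isolated)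
Conditions: POCl3, DMF, 0 °C to rt; then H2O, 0 °C to rt; chromatography
Reagents that add atoms: N,N-dimethylformamide CN(C)C=O; water O
Why: Vilsmeier–Haack formylation: the chloroiminium ion should attack mainly the carbon para to the free hydroxyl, between the two benzyloxy groups, as the closely related 3,5-dimethoxyphenol is known to do; the ortho-formyl isomer expected as the minor product is internally hydrogen-bonded, much less polar and should be removable by chromatography.

Step 2
Reactants: 3 2,6-bis(benzyloxy)-4-hydroxybenzaldehyde
Product: 4 2,6-bis(benzyloxy)-4-(prop-2-en-1-yloxy)benzaldehyde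
Conditions: allyl bromide, K2CO3, DMF, rt
Reagents that add atoms: allyl bromide C=CCBr
Why: Williamson etherification of the acidic para-hydroxyl (a vinylogous carboxylic acid); the allyl ether should withstand alkoxide, hot hydroxide, trifluoroacetic acid and MgI2 and can later be removed by zerovalent palladium without touching benzyl or methyl ethers.

Step 3
Reactants: 4 2,6-bis(benzyloxy)-4-(prop-2-en-1-yloxy)benzaldehyde
Product: 6 2-[2,6-bis(benzyloxy)-4-(prop-2-en-1-yloxy)phenyl]acetonitrile, via tosyloxazoline adduct 5 (not isolated)
Conditions: TosMIC, t-BuOK, DME, −40 °C; then MeOH, reflux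
Reagents that add atoms: tosylmethyl isocyanide [C-]#[N+]CS(=O)(=O)c1ccc(C)cc1
Why: Van Leusen reductive cyanation: the TosMIC anion adds to the aldehyde and closes to oxazoline 5, which on base-induced ring opening and methanolysis loses formate and sulfinate, so that the aldehyde carbon becomes the benzylic CH2 and the nitrile carbon is new; no acid is involved, so the 2,4,6-trialkoxybenzyl position is never ionised.

Step 4
Reactants: 6 2-[2,6-bis(benzyloxy)-4-(prop-2-en-1-yloxy)phenyl]acetonitrile
Product: 8 2-[2,6-bis(benzyloxy)-4-(prop-2-en-1-yloxy)phenyl]acetic acid, via primary amide 7 (not isolated)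
Conditions: KOH, EtOH/H2O, reflux; then aq. HCl, 0 °C
Reagents that add atoms: potassium hydroxide [K+].[OH-]; water O
Why: Alkaline nitrile hydrolysis through amide 7; allyl, benzyl and aryl ethers are inert to hot aqueous hydroxide, and cold acidification frees the arylacetic acid.

Step 5
Reactants: 8 2-[2,6-bis(benzyloxy)-4-(prop-2-en-1-yloxy)phenyl]acetic acid; 9 1,3,5-trimethoxybenzene
Product: 11 2-[2,6-bis(benzyloxy)-4-(prop-2-en-1-yloxy)phenyl]-1-(2,4,6-trimethoxyphenyl)ethan-1-one, via mixed trifluoroacetic anhydride 10 (not isolated)
Conditions: (CF3CO)2O, CH2Cl2, 0 °C; then 9 (3 eq), 0 °C to rt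
Reagents that add atoms: none
Why: Friedel–Crafts acylation through the acyl trifluoroacetate 10, a mild, metal-free activation that the highly nucleophilic arene 9, used in excess, should intercept at 0 °C; the symmetry of 9 excludes positional isomers and the absence of a strong Lewis acid should spare the benzyl and allyl ethers.

Step 6
Reactants: 11 2-[2,6-bis(benzyloxy)-4-(prop-2-en-1-yloxy)phenyl]-1-(2,4,6-trimethoxyphenyl)ethan-1-one
Product: 12 2-[2,6-bis(benzyloxy)-4-(prop-2-en-1-yloxy)phenyl]-1-(2-hydroxy-4,6-dimethoxyphenyl)ethan-1-one
Conditions: MgI2·OEt2 (3 eq), toluene, 80 °C; then aq. HCl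
Reagents that add atoms: none
Why: Chelation-controlled ether cleavage: magnesium held between the ketone oxygen and an ortho methoxy group activates that methyl for attack by iodide, and the magnesium phenoxide chelate so formed shuts down the second ortho methoxy group; ethers that cannot form a six-membered chelate with the carbonyl (the ring-D benzyl and allyl ethers, the para methoxy group) should remain.

Step 7
Reactants: 12 2-[2,6-bis(benzyloxy)-4-(prop-2-en-1-yloxy)phenyl]-1-(2-hydroxy-4,6-dimethoxyphenyl)ethan-1-one; 13 4-methoxybenzoyl chloride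
Product: 16 3-[2,6-bis(benzyloxy)-4-(prop-2-en-1-yloxy)phenyl]-5,7-dimethoxy-2-(4-methoxyphenyl)-4H-chromen-4-one, via aryl 4-methoxybenzoate 14 (not isolated), via 1,3-diketone 15 (not isolated)
Conditions: 13 (2.2 eq), K2CO3, acetone, reflux; then p-TsOH·H2O (cat.), toluene, 60 °C
Reagents that add atoms: none
Why: Baker–Venkataraman route to a 2,3-diarylchromone: O-aroylation gives ester 14, the enolate of the doubly activated benzylic CH2 takes over the aroyl group through a six-membered transition state to give diketone 15, and acid-catalysed cyclodehydration closes ring C with the anisyl group at C2 and ring D at C3 by construction.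

Step 8
Reactants: 16 3-[2,6-bis(benzyloxy)-4-(prop-2-en-1-yloxy)phenyl]-5,7-dimethoxy-2-(4-methoxyphenyl)-4H-chromen-4-one
Product: 17 3-[2,6-bis(benzyloxy)-4-hydroxyphenyl]-5,7-dimethoxy-2-(4-methoxyphenyl)-4H-chromen-4-one
Conditions: Pd(PPh3)4 (5 mol%), morpholine, THF, rt
Reagents that add atoms: none
Why: Tsuji–Trost deallylation: zerovalent palladium ionises the allyl aryl ether to a π-allyl complex and the phenoxide, and morpholine traps the allyl group; benzyl and methyl ethers and the 2-arylchromone are inert.

Step 9
Reactants: 18 1-(benzyloxy)-4-iodobenzene; 19 ethyl prop-2-ynoate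
Product: 20 ethyl 3-[4-(benzyloxy)phenyl]prop-2-ynoate
Conditions: PdCl2(PPh3)2 (2 mol%), CuI (4 mol%), K2CO3, THF, 65 °C
Reagents that add atoms: none
Why: Sonogashira coupling with a carbonate base in place of an amine, which avoids conjugate addition of an amine to the propiolate; the aryl iodide is unhindered.

Step 10
Reactants: 17 3-[2,6-bis(benzyloxy)-4-hydroxyphenyl]-5,7-dimethoxy-2-(4-methoxyphenyl)-4H-chromen-4-one; 20 ethyl 3-[4-(benzyloxy)phenyl]prop-2-ynoate
Product: 21 ethyl (2Z)-3-[4-(benzyloxy)phenyl]-3-{3,5-bis(benzyloxy)-4-[5,7-dimethoxy-2-(4-methoxyphenyl)-4-oxo-4H-chromen-3-yl]phenoxy}prop-2-enoate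
Conditions: Cs2CO3 (0.3 eq), DMF, 70 °C
Reagents that add atoms: none
Why: Oxa-Michael addition of the unhindered phenoxide of 17 to the β-carbon of ynoate 20; protonation of the vinyl anion anti to the new C–O bond places the ester cis to the aryloxy group (Z), and any E isomer is carried on because both geometries should converge in step 12.

Step 11
Reactants: 21 ethyl (2Z)-3-[4-(benzyloxy)phenyl]-3-{3,5-bis(benzyloxy)-4-[5,7-dimethoxy-2-(4-methoxyphenyl)-4-oxo-4H-chromen-3-yl]phenoxy}prop-2-enoate
Product: 22 (2Z)-3-[4-(benzyloxy)phenyl]-3-{3,5-bis(benzyloxy)-4-[5,7-dimethoxy-2-(4-methoxyphenyl)-4-oxo-4H-chromen-3-yl]phenoxy}prop-2-enoic acid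
Conditions: LiOH·H2O, THF/MeOH/H2O, rt; then aq. HCl to pH 3, 0 °C
Reagents that add atoms: lithium hydroxide [Li+].[OH-]
Why: Ester saponification with LiOH at room temperature, chosen to limit addition–elimination at the β-carbon; cold, weakly acidic work-up avoids hydrolysis of the enol ether.

Step 12
Reactants: 22 (2Z)-3-[4-(benzyloxy)phenyl]-3-{3,5-bis(benzyloxy)-4-[5,7-dimethoxy-2-(4-methoxyphenyl)-4-oxo-4H-chromen-3-yl]phenoxy}prop-2-enoic acid
Product: 24 5,7-bis(benzyloxy)-2-[4-(benzyloxy)phenyl]-6-[5,7-dimethoxy-2-(4-methoxyphenyl)-4-oxo-4H-chromen-3-yl]-4H-chromen-4-one, via acid chloride 23 (not isolated)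
Conditions: (COCl)2, DMF (cat.), CH2Cl2, 0 °C; concentrate; SnCl4 (2.5 eq), CH2Cl2, −78 to −20 °C
Reagents that add atoms: none
Why: Ruhemann-type flavone synthesis by intramolecular Friedel–Crafts acylation: oxalyl chloride with catalytic DMF converts the acid into acid chloride 23, and SnCl4 ionises it to an acylium ion that is stabilised as a vinylogous oxocarbenium ion by the β-aryloxy oxygen. The ring-D carbon ortho to that oxygen, which is also ortho to one benzyloxy group and para to the other, attacks the acyl carbon, and loss of a proton (as HCl) restores the aromatic ring and completes the C4–C4a bond of unit 2. Ring E closes as a six-membered pyranone in which the acyl C=O stays exocyclic and the attacked arene bond C4a–C8a becomes part of the new ring; the closest known reaction type is the Lewis-acid cyclisation of β-aryloxycinnamoyl chlorides to flavones. No stereocentre is formed. The step needs site selectivity on ring D, and the substrate secures it by symmetry: the two carbons ortho to the ether oxygen are equivalent, so either closure gives the 6-linked product and no 8-linked isomer can arise. It also needs the acyl group cis to the aryloxy group; the Z geometry from step 10 provides this, and any E isomer should equilibrate through the push–pull acylium ion faster than it can close onto the unactivated ortho carbon of ring F to give an indenone. Low temperature and the mild tin halide are expected to spare the benzyl ethers, and loss of the benzyl group peri to the new carbonyl would be harmless because step 13 removes all of them.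

Step 13
Reactants: 24 5,7-bis(benzyloxy)-2-[4-(benzyloxy)phenyl]-6-[5,7-dimethoxy-2-(4-methoxyphenyl)-4-oxo-4H-chromen-3-yl]-4H-chromen-4-one
Product: 25 5,7-dihydroxy-6-[5-hydroxy-7-methoxy-2-(4-methoxyphenyl)-4-oxo-4H-chromen-3-yl]-2-(4-hydroxyphenyl)-4H-chromen-4-one
Conditions: BCl3 (8 eq), C6HMe5 (6 eq), CH2Cl2, −78 °C to rt; then H2O
Reagents that add atoms: none
Why: Lewis-acid ether cleavage: BCl3 removes aryl benzyl ethers at low temperature, with pentamethylbenzene trapping the benzyl cations, and on warming cleaves the methyl ether peri to the unit 1 carbonyl through a boron chelate, while the non-chelated 7- and 4′-methyl ethers of unit 1 should remain; the absence of hot protic acid avoids Wessely–Moser isomerisation of the 6-linked unit 2.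

**Compound list**

1 | 3,5-bis(benzyloxy)phenol | Oc1cc(OCc2ccccc2)cc(OCc2ccccc2)c1 | starting material
2 | N-{[2,6-bis(benzyloxy)-4-hydroxyphenyl]methylidene}-N-methylmethanaminium chloride | C[N+](C)=Cc1c(OCc2ccccc2)cc(O)cc1OCc1ccccc1.[Cl-] | intermediate
3 | 2,6-bis(benzyloxy)-4-hydroxybenzaldehyde | O=Cc1c(OCc2ccccc2)cc(O)cc1OCc1ccccc1 | intermediate
4 | 2,6-bis(benzyloxy)-4-(prop-2-en-1-yloxy)benzaldehyde | O=Cc1c(OCc2ccccc2)cc(OCC=C)cc1OCc1ccccc1 | intermediate
5 | 5-[2,6-bis(benzyloxy)-4-(prop-2-en-1-yloxy)phenyl]-4-(4-methylbenzenesulfonyl)-4,5-dihydro-1,3-oxazole (transient, racemic, relative configuration not defined) | Cc1ccc(cc1)S(=O)(=O)C1N=COC1c1c(OCc2ccccc2)cc(OCC=C)cc1OCc1ccccc1 | intermediate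
6 | 2-[2,6-bis(benzyloxy)-4-(prop-2-en-1-yloxy)phenyl]acetonitrile | N#CCc1c(OCc2ccccc2)cc(OCC=C)cc1OCc1ccccc1 | intermediate
7 | 2-[2,6-bis(benzyloxy)-4-(prop-2-en-1-yloxy)phenyl]acetamide | NC(=O)Cc1c(OCc2ccccc2)cc(OCC=C)cc1OCc1ccccc1 | intermediate
8 | 2-[2,6-bis(benzyloxy)-4-(prop-2-en-1-yloxy)phenyl]acetic acid | OC(=O)Cc1c(OCc2ccccc2)cc(OCC=C)cc1OCc1ccccc1 | intermediate
9 | 1,3,5-trimethoxybenzene | COc1cc(OC)cc(OC)c1 | starting material
10 | 2-[2,6-bis(benzyloxy)-4-(prop-2-en-1-yloxy)phenyl]acetic trifluoroacetic anhydride | O=C(Cc1c(OCc2ccccc2)cc(OCC=C)cc1OCc1ccccc1)OC(=O)C(F)(F)F | intermediate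
11 | 2-[2,6-bis(benzyloxy)-4-(prop-2-en-1-yloxy)phenyl]-1-(2,4,6-trimethoxyphenyl)ethan-1-one | COc1cc(OC)c(C(=O)Cc2c(OCc3ccccc3)cc(OCC=C)cc2OCc2ccccc2)c(OC)c1 | intermediate
12 | 2-[2,6-bis(benzyloxy)-4-(prop-2-en-1-yloxy)phenyl]-1-(2-hydroxy-4,6-dimethoxyphenyl)ethan-1-one | COc1cc(O)c(C(=O)Cc2c(OCc3ccccc3)cc(OCC=C)cc2OCc2ccccc2)c(OC)c1 | intermediate
13 | 4-methoxybenzoyl chloride | COc1ccc(C(=O)Cl)cc1 | starting material
14 | 2-{[2,6-bis(benzyloxy)-4-(prop-2-en-1-yloxy)phenyl]acetyl}-3,5-dimethoxyphenyl 4-methoxybenzoate | COc1ccc(C(=O)Oc2cc(OC)cc(OC)c2C(=O)Cc2c(OCc3ccccc3)cc(OCC=C)cc2OCc2ccccc2)cc1 | intermediate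
15 | 2-[2,6-bis(benzyloxy)-4-(prop-2-en-1-yloxy)phenyl]-1-(2-hydroxy-4,6-dimethoxyphenyl)-3-(4-methoxyphenyl)propane-1,3-dione (racemic at the enolisable central carbon) | COc1ccc(C(=O)C(C(=O)c2c(O)cc(OC)cc2OC)c2c(OCc3ccccc3)cc(OCC=C)cc2OCc2ccccc2)cc1 | intermediate
16 | 3-[2,6-bis(benzyloxy)-4-(prop-2-en-1-yloxy)phenyl]-5,7-dimethoxy-2-(4-methoxyphenyl)-4H-chromen-4-one | COc1ccc(-c2oc3cc(OC)cc(OC)c3c(=O)c2-c2c(OCc3ccccc3)cc(OCC=C)cc2OCc2ccccc2)cc1 | intermediate
17 | 3-[2,6-bis(benzyloxy)-4-hydroxyphenyl]-5,7-dimethoxy-2-(4-methoxyphenyl)-4H-chromen-4-one | COc1ccc(-c2oc3cc(OC)cc(OC)c3c(=O)c2-c2c(OCc3ccccc3)cc(O)cc2OCc2ccccc2)cc1 | intermediate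
18 | 1-(benzyloxy)-4-iodobenzene | Ic1ccc(OCc2ccccc2)cc1 | starting material
19 | ethyl prop-2-ynoate (ethyl propiolate) | C#CC(=O)OCC | starting material
20 | ethyl 3-[4-(benzyloxy)phenyl]prop-2-ynoate | CCOC(=O)C#Cc1ccc(OCc2ccccc2)cc1 | intermediate
21 | ethyl (2Z)-3-[4-(benzyloxy)phenyl]-3-{3,5-bis(benzyloxy)-4-[5,7-dimethoxy-2-(4-methoxyphenyl)-4-oxo-4H-chromen-3-yl]phenoxy}prop-2-enoate | CCOC(=O)/C=C(\Oc1cc(OCc2ccccc2)c(-c2c(-c3ccc(OC)cc3)oc3cc(OC)cc(OC)c3c2=O)c(OCc2ccccc2)c1)c1ccc(OCc2ccccc2)cc1 | intermediate
22 | (2Z)-3-[4-(benzyloxy)phenyl]-3-{3,5-bis(benzyloxy)-4-[5,7-dimethoxy-2-(4-methoxyphenyl)-4-oxo-4H-chromen-3-yl]phenoxy}prop-2-enoic acid | O=C(O)/C=C(\Oc1cc(OCc2ccccc2)c(-c2c(-c3ccc(OC)cc3)oc3cc(OC)cc(OC)c3c2=O)c(OCc2ccccc2)c1)c1ccc(OCc2ccccc2)cc1 | intermediate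
23 | (2Z)-3-[4-(benzyloxy)phenyl]-3-{3,5-bis(benzyloxy)-4-[5,7-dimethoxy-2-(4-methoxyphenyl)-4-oxo-4H-chromen-3-yl]phenoxy}prop-2-enoyl chloride | O=C(Cl)/C=C(\Oc1cc(OCc2ccccc2)c(-c2c(-c3ccc(OC)cc3)oc3cc(OC)cc(OC)c3c2=O)c(OCc2ccccc2)c1)c1ccc(OCc2ccccc2)cc1 | intermediate
24 | 5,7-bis(benzyloxy)-2-[4-(benzyloxy)phenyl]-6-[5,7-dimethoxy-2-(4-methoxyphenyl)-4-oxo-4H-chromen-3-yl]-4H-chromen-4-one | COc1ccc(-c2oc3cc(OC)cc(OC)c3c(=O)c2-c2c(OCc3ccccc3)cc3oc(-c4ccc(OCc5ccccc5)cc4)cc(=O)c3c2OCc2ccccc2)cc1 | intermediate
25 | 5,7-dihydroxy-6-[5-hydroxy-7-methoxy-2-(4-methoxyphenyl)-4-oxo-4H-chromen-3-yl]-2-(4-hydroxyphenyl)-4H-chromen-4-one (CNP0273448.0) | COc1ccc(-c2oc3cc(OC)cc(O)c3c(=O)c2-c2c(O)cc3oc(-c4ccc(O)cc4)cc(=O)c3c2O)cc1 | target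

**Step count and risk**

Total: 13 steps. Longest linear sequence: 12 steps (steps 1–8 and 10–13, from 1 to 25); step 9 prepares ynoate 20 in a side branch.

Least certain steps:

Step 12 (key step). What may go wrong is Lewis-acid cleavage of ring-D benzyl ethers followed by benzylation at carbon. Ring closure may also be slow because the lone pair of the ether oxygen is engaged in the push–pull acylium ion, which would let hydrolysis of the enol ether on work-up, or closure of E-configured material onto ring F, compete. The fallback sets out from 17 and returns at 24, and builds ring E by the acetophenone route on the same symmetric phenol. C-acetylation of 17 ortho to the free hydroxyl (Ac2O, BF3·OEt2, rt; both ortho carbons are equivalent) should give 3-[3-acetyl-2,6-bis(benzyloxy)-4-hydroxyphenyl]-5,7-dimethoxy-2-(4-methoxyphenyl)-4H-chromen-4-one F1. O-acylation with 4-(benzyloxy)benzoyl chloride in pyridine gives 2-acetyl-3,5-bis(benzyloxy)-4-[5,7-dimethoxy-2-(4-methoxyphenyl)-4-oxo-4H-chromen-3-yl]phenyl 4-(benzyloxy)benzoate F2. Baker–Venkataraman acyl transfer (t-BuOK, THF) gives 1-{2,4-bis(benzyloxy)-3-[5,7-dimethoxy-2-(4-methoxyphenyl)-4-oxo-4H-chromen-3-yl]-6-hydroxyphenyl}-3-[4-(benzyloxy)phenyl]propane-1,3-dione F3, and cyclodehydration with catalytic p-TsOH in toluene gives 24.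

Step 1. What may go wrong is poor positional selectivity of the formylation, with attack ortho instead of para to the hydroxyl and a difficult separation. The fallback sets out from 1 and returns at 8, and fixes the para position by oxidation instead of electrophilic substitution. Teuber oxidation of 1 with (KSO3)2NO gives 2,6-bis(benzyloxy)cyclohexa-2,5-diene-1,4-dione F4. The lithium enolate of ethyl acetate (LDA, THF, −78 °C) adds to the more electrophilic carbonyl, the one between the two benzyloxy-bearing carbons, to give ethyl 2-[2,6-bis(benzyloxy)-1-hydroxy-4-oxocyclohexa-2,5-dien-1-yl]acetate F5. Reductive aromatisation with Zn in AcOH gives ethyl 2-[2,6-bis(benzyloxy)-4-hydroxyphenyl]acetate F6. Allylation (allyl bromide, K2CO3) gives ethyl 2-[2,6-bis(benzyloxy)-4-(prop-2-en-1-yloxy)phenyl]acetate F7, and LiOH then gives 8.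

Step 5. What may go wrong is participation of an ortho benzyloxy oxygen in the activated acyl group with loss of benzyl (lactonisation to a benzofuranone), or acylation of ring D of a second molecule instead of 9. The fallback sets out from 8 and 9 and returns at 11, and reverses the polarity so that no acylium-type species is formed next to ring D. Acid 8 is converted with carbonyldiimidazole and N,O-dimethylhydroxylamine hydrochloride into 2-[2,6-bis(benzyloxy)-4-(prop-2-en-1-yloxy)phenyl]-N-methoxy-N-methylacetamide F8. Arene 9 is lithiated with n-BuLi in THF at 0 °C to (2,4,6-trimethoxyphenyl)lithium F9, and F9 adds to F8 at −78 °C to give 11 after aqueous work-up.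

Step 7. What may go wrong is stalling at the O-aroyl ester because acyl transfer to the crowded benzylic carbon is slow, or cleavage of that ester by adventitious water. The fallback sets out from 12 and returns at 16, and brings in ring B at the aldehyde oxidation level. Condensation of 12 with 4-methoxybenzaldehyde (piperidine, EtOH, reflux; Knoevenagel condensation followed by oxa-Michael ring closure) should give 3-[2,6-bis(benzyloxy)-4-(prop-2-en-1-yloxy)phenyl]-5,7-dimethoxy-2-(4-methoxyphenyl)-2,3-dihydro-4H-chromen-4-one F10 as a racemic mixture of diastereomers. Dehydrogenation with DDQ in dioxane at reflux converts both into 16.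

Step 13. What may go wrong is incomplete cleavage of the peri methyl ether, further demethylation at O7 and O4′ of unit 1 on long exposure, or benzylation of the electron-rich rings at carbon. The fallback sets out from 24 and returns at 25, and separates the two tasks. Hydrogenolysis (H2, Pd/C, THF/MeOH) removes the three benzyl groups to give 5,7-dihydroxy-2-(4-hydroxyphenyl)-6-[5,7-dimethoxy-2-(4-methoxyphenyl)-4-oxo-4H-chromen-3-yl]-4H-chromen-4-one F11. AlCl3 in MeCN then cleaves only the methyl ether chelated to the unit 1 carbonyl to give 25.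

**Further compounds**

F1 | step 12 | 3-[3-acetyl-2,6-bis(benzyloxy)-4-hydroxyphenyl]-5,7-dimethoxy-2-(4-methoxyphenyl)-4H-chromen-4-one | COc1ccc(-c2oc3cc(OC)cc(OC)c3c(=O)c2-c2c(OCc3ccccc3)cc(O)c(C(C)=O)c2OCc2ccccc2)cc1
F2 | step 12 | 2-acetyl-3,5-bis(benzyloxy)-4-[5,7-dimethoxy-2-(4-methoxyphenyl)-4-oxo-4H-chromen-3-yl]phenyl 4-(benzyloxy)benzoate | COc1ccc(-c2oc3cc(OC)cc(OC)c3c(=O)c2-c2c(OCc3ccccc3)cc(OC(=O)c3ccc(OCc4ccccc4)cc3)c(C(C)=O)c2OCc2ccccc2)cc1
F3 | step 12 | 1-{2,4-bis(benzyloxy)-3-[5,7-dimethoxy-2-(4-methoxyphenyl)-4-oxo-4H-chromen-3-yl]-6-hydroxyphenyl}-3-[4-(benzyloxy)phenyl]propane-1,3-dione | COc1ccc(-c2oc3cc(OC)cc(OC)c3c(=O)c2-c2c(OCc3ccccc3)cc(O)c(C(=O)CC(=O)c3ccc(OCc4ccccc4)cc3)c2OCc2ccccc2)cc1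
F4 | step 1 | 2,6-bis(benzyloxy)cyclohexa-2,5-diene-1,4-dione | O=C1C=C(OCc2ccccc2)C(=O)C(OCc2ccccc2)=C1
F5 | step 1 | ethyl 2-[2,6-bis(benzyloxy)-1-hydroxy-4-oxocyclohexa-2,5-dien-1-yl]acetate | CCOC(=O)CC1(O)C(OCc2ccccc2)=CC(=O)C=C1OCc1ccccc1
F6 | step 1 | ethyl 2-[2,6-bis(benzyloxy)-4-hydroxyphenyl]acetate | CCOC(=O)Cc1c(OCc2ccccc2)cc(O)cc1OCc1ccccc1
F7 | step 1 | ethyl 2-[2,6-bis(benzyloxy)-4-(prop-2-en-1-yloxy)phenyl]acetate | CCOC(=O)Cc1c(OCc2ccccc2)cc(OCC=C)cc1OCc1ccccc1
F8 | step 5 | 2-[2,6-bis(benzyloxy)-4-(prop-2-en-1-yloxy)phenyl]-N-methoxy-N-methylacetamide | CON(C)C(=O)Cc1c(OCc2ccccc2)cc(OCC=C)cc1OCc1ccccc1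
F9 | step 5 | (2,4,6-trimethoxyphenyl)lithium | [Li]c1c(OC)cc(OC)cc1OC
F10 | step 7 | 3-[2,6-bis(benzyloxy)-4-(prop-2-en-1-yloxy)phenyl]-5,7-dimethoxy-2-(4-methoxyphenyl)-2,3-dihydro-4H-chromen-4-one (racemic mixture of diastereomers, configuration not defined) | COc1ccc(C2Oc3cc(OC)cc(OC)c3C(=O)C2c2c(OCc3ccccc3)cc(OCC=C)cc2OCc2ccccc2)cc1
F11 | step 13 | 5,7-dihydroxy-2-(4-hydroxyphenyl)-6-[5,7-dimethoxy-2-(4-methoxyphenyl)-4-oxo-4H-chromen-3-yl]-4H-chromen-4-one | COc1ccc(-c2oc3cc(OC)cc(OC)c3c(=O)c2-c2c(O)cc3oc(-c4ccc(O)cc4)cc(=O)c3c2O)cc1
A1 | alternative 1 | 3-[2,6-bis(benzyloxy)-4-(triisopropylsilyloxy)phenyl]-5,7-dimethoxy-2-(4-methoxyphenyl)chromen-4-one | COc1ccc(-c2oc3cc(OC)cc(OC)c3c(=O)c2-c2c(OCc3ccccc3)cc(O[Si](C(C)C)(C(C)C)C(C)C)cc2OCc2ccccc2)cc1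
A2 | alternative 1 | 3-[2,6-bis(benzyloxy)-4-(triisopropylsilyloxy)phenyl]-1-[2,4-dimethoxy-6-(methoxymethoxy)phenyl]-3-(4-methoxyphenyl)prop-2-en-1-one (either alkene geometry) | COCOc1cc(OC)cc(OC)c1C(=O)C=C(c1ccc(OC)cc1)c1c(OCc2ccccc2)cc(O[Si](C(C)C)(C(C)C)C(C)C)cc1OCc1ccccc1
A3 | alternative 2 | 3-[2,6-bis(benzyloxy)-4-(methoxymethoxy)phenyl]-5,7-dimethoxy-2-(4-methoxyphenyl)chromen-4-one | COc1ccc(-c2oc3cc(OC)cc(OC)c3c(=O)c2-c2c(OCc3ccccc3)cc(OCOC)cc2OCc2ccccc2)cc1
A4 | alternative 2 | 2-hydroxy-4,6-dimethoxybenzaldehyde | COc1cc(O)c(C=O)c(OC)c1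
A5 | alternative 2 | 1,3-bis(benzyloxy)-5-(methoxymethoxy)-2-[(4-methoxyphenyl)ethynyl]benzene | COCOc1cc(OCc2ccccc2)c(C#Cc2ccc(OC)cc2)c(OCc2ccccc2)c1
A6 | alternative 3 | 3-[2,6-bis(benzyloxy)-4-hydroxyphenyl]-5,7-dimethoxy-2-(4-methoxyphenyl)chromen-4-one | COc1ccc(-c2oc3cc(OC)cc(OC)c3c(=O)c2-c2c(OCc3ccccc3)cc(O)cc2OCc2ccccc2)cc1
A7 | alternative 3 | 2-iodo-1,5-dimethoxy-3-(methoxymethoxy)benzene | COCOc1cc(OC)cc(OC)c1I
A8 | alternative 3 | 2-[2,6-bis(benzyloxy)-4-(methoxymethoxy)phenyl]-1-(4-methoxyphenyl)ethan-1-one | COCOc1cc(OCc2ccccc2)c(CC(=O)c2ccc(OC)cc2)c(OCc2ccccc2)c1
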